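Ring B (C5–C10 in labdane numbering; ring A is C1–C5 plus C10) is read as a latent 2-methylcyclohexenone: C9, which carries the side chain, is a ketone carbon between its α-carbons C8 and C10, and C5–C6–C7 is an enal. An acyclic keto enal, (E)-4,4,8-trimethyl-9-oxoundec-2-enal, is therefore folded in one amine-catalysed operation: Michael addition of C10 to C5 (bond C5–C10) closes ring A and sets both stereocentres, and aldol condensation of C8 onto C7 (bond C7–C8) closes ring B. The quaternary C4 protects the enal from γ-enolisation. The enone is turned into the C8=C9 enol triflate and coupled with a side chain made from the (S)-Roche ester.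

Key step: step 5

Remark on numbering: C4 carries the geminal methyls, C8 the vinylic methyl, C9 the side chain C11–C18 (C17 is the α-carbon of the acid, C18 the carboxyl carbon).
Assumption: 2-methylpent-1-en-3-one (4) is taken as a catalogue compound; compounds 5–7 are used as racemates because their only stereocentre (future C10) is erased by enolisation in step 5.

Step 1
Reactants: 1 methyl 3,3-dimethylpent-4-enoate
Product: 2 3,3-dimethylpent-4-en-1-ol
Conditions: LiAlH4, Et2O, 0 °C → rt
Reagents that add atoms: none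
Why: Hydride reduction of the ester to the primary alcohol, to which the isolated terminal alkene is inert.

Step 2
Reactants: 2 3,3-dimethylpent-4-en-1-ol
Product: 3 5-iodo-3,3-dimethylpent-1-ene
Conditions: I2, PPh3, imidazole, CH2Cl2, 0 °C → rt
Reagents that add atoms: iodine, II
Why: Appel iodination, in which iodide displaces the alkoxyphosphonium group at the unhindered primary carbon.

Step 3
Reactants: 3 5-iodo-3,3-dimethylpent-1-ene; 4 2-methylpent-1-en-3-one (3 equiv)
Product: 5 4,8,8-trimethyldec-9-en-3-one (racemic)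
Conditions: (Me3Si)3SiH, AIBN (cat.), toluene, 80 °C
Reagents that add atoms: none
Why: Giese addition, in which the primary radical from 3 adds to the unsubstituted terminus of the 1,1-disubstituted enone and the α-keto radical is reduced by the silane; the new centre is formed racemic, which is immaterial.

Step 4
Reactants: 5 4,8,8-trimethyldec-9-en-3-one
Product: 7 (E)-4,4,8-trimethyl-9-oxoundec-2-enal (racemic), via 2,2,6-trimethyl-7-oxononanal 6 (not isolated)
Conditions: O3, CH2Cl2, −78 °C; PPh3, −78 °C → rt; solvent exchange to toluene, Ph3P=CHCHO, 80 °C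
Reagents that add atoms: ozone, [O-][O+]=O (aldehyde oxygen of 6); (triphenylphosphoranylidene)acetaldehyde, O=CC=P(c1ccccc1)(c1ccccc1)c1ccccc1
Why: Ozonolysis of the only alkene unveils the neopentyl aldehyde, and the stabilised ylide then reacts with the aldehyde but not with the ketone to give the (E)-enal (Wittig olefination under thermodynamic E control).

Step 5
Reactants: 7 (E)-4,4,8-trimethyl-9-oxoundec-2-enal (racemic)
Product: 9 (4aS,8aS)-2,5,5,8a-tetramethyl-4a,5,6,7,8,8a-hexahydronaphthalen-1(4H)-one, via keto aldehyde 8 (not isolated)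
Conditions: (S)-2-[diphenyl(trimethylsilyloxy)methyl]pyrrolidine (20 mol %), PhCO2H (20 mol %), toluene (0.05 M), 40 °C; then TsOH·H2O (20 mol %), 60 °C
Reagents that add atoms: none
Why: The amine condenses with the enal to an (E)-iminium ion; the more substituted enol of the C9 ketone adds through C10 to C5 (bond C5–C10), and the aldehyde iminium ion regenerated at C7 is then attacked by the enol of the only α-carbon left, C8 (bond C7–C8), after which loss of the amine (or of water under TsOH) gives the conjugated enone. The closest known reaction type is the prolinol-silyl-ether-catalysed Michael/aldol-condensation annulation of carbonyl pronucleophiles with enals, an organocatalytic Robinson-type annulation, run here intramolecularly with [3+3] connectivity. Ring A closes by a 6-(enolexo)-exo-trig conjugate addition and ring B by a 6-(enolendo)-exo-trig aldol addition. C5 is set by the catalyst, whose diphenyl(silyloxy)methyl group shields one face of the s-trans iminium ion so that the (S)-amine should deliver C10 to the face giving (5S); C10 is set by relay through a chair-like transition state that keeps the two reacting arms (C9 and C6) pseudo-equatorial and the C10 methyl and H5 pseudo-axial and anti, which gives the trans (5S,10S) pair, and the racemic centre of 7 is erased by enolisation so that both enantiomers converge. The step needs the Michael donor to be C10 and not C8 and the enal to stay a pure acceptor: only C10 reaches C5 through a six-membered ring (C8 would need an eight-membered one), only C8 can then reach C7, and the quaternary C4 leaves the enal without γ-hydrogens, so dienamine formation is impossible. The main risk is the low nucleophilicity of an unactivated ketone enol toward a β-neopentyl iminium ion, met by acid co-catalysis and warming.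

Step 6
Reactants: 9 (4aS,8aS)-2,5,5,8a-tetramethyl-4a,5,6,7,8,8a-hexahydronaphthalen-1(4H)-one
Product: 10 (4aS,8aS)-2,5,5,8a-tetramethyl-3,4,4a,5,6,7,8,8a-octahydronaphthalen-1-yl trifluoromethanesulfonate
Conditions: LiBH(s-Bu)3, THF, −78 °C; then PhNTf2, −78 → 0 °C
Reagents that add atoms: N-phenylbis(trifluoromethanesulfonimide), O=S(=O)(N(c1ccccc1)S(=O)(=O)C(F)(F)F)C(F)(F)F
Why: Conjugate reduction with enolate trapping, in which hydride adds to the unsubstituted β-carbon C7 (1,2-attack at C9 is blocked by the quaternary C10) and the single possible enolate is O-sulfonylated to fix the C8=C9 double bond.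

Step 7
Reactants: 11 methyl (S)-3-hydroxy-2-methylpropanoate ((S)-Roche ester)
Product: 12 methyl (S)-3-[(tert-butyldimethylsilyl)oxy]-2-methylpropanoate
Conditions: TBSCl, imidazole, CH2Cl2, rt
Reagents that add atoms: tert-butyldimethylsilyl chloride, CC(C)(C)[Si](C)(C)Cl
Why: Silylation of the primary alcohol under conditions too mild to epimerise the α-centre.

Step 8
Reactants: 12 methyl (S)-3-[(tert-butyldimethylsilyl)oxy]-2-methylpropanoate
Product: 13 (S)-3-[(tert-butyldimethylsilyl)oxy]-2-methylpropanal
Conditions: i-Bu2AlH (1.05 equiv), CH2Cl2, −78 °C; product used crude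
Reagents that add atoms: none
Why: Partial reduction, in which the aluminium hemiacetal is stable at −78 °C and releases the aldehyde only on work-up, so the α-centre should be retained.

Step 9
Reactants: 13 (S)-3-[(tert-butyldimethylsilyl)oxy]-2-methylpropanal
Product: 14 tert-butyl{[(2R,3E)-4-iodo-2-methylbut-3-en-1-yl]oxy}dimethylsilane
Conditions: CrCl2, CHI3, THF/dioxane, 0 °C → rt
Reagents that add atoms: iodoform, IC(I)I
Why: Takai olefination, in which the non-basic geminal dichromium reagent should give the (E)-vinyl iodide without touching the stereocentre (the descriptor changes from S to R only through priorities).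

Step 10
Reactants: 15 but-3-yn-1-ol; 14 tert-butyl{[(2R,3E)-4-iodo-2-methylbut-3-en-1-yl]oxy}dimethylsilane
Product: 17 (3E,5E,7R)-8-[(tert-butyldimethylsilyl)oxy]-3,7-dimethylocta-3,5-dien-1-ol, via alkenylalane 16 (not isolated)
Conditions: Me3Al (3 equiv), Cp2ZrCl2 (25 mol %), CH2Cl2, 0 °C → rt; then 14, ZnCl2, Pd(PPh3)4 (5 mol %), THF, rt
Reagents that add atoms: trimethylaluminium, C[Al](C)C
Why: Zirconium-catalysed syn-methylalumination of the terminal alkyne (methyl to the internal carbon) gives the (E)-alkenylalane, which couples with retention at both partners through zinc and zerovalent palladium (Negishi coupling) to give the (3E,5E)-diene.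

Step 11
Reactants: 17 (3E,5E,7R)-8-[(tert-butyldimethylsilyl)oxy]-3,7-dimethylocta-3,5-dien-1-ol
Product: 18 tert-butyl{[(2R,3E,5E)-8-iodo-2,6-dimethylocta-3,5-dien-1-yl]oxy}dimethylsilane
Conditions: I2, PPh3, imidazole, CH2Cl2, 0 °C
Reagents that add atoms: iodine, II
Why: Appel iodination of the primary homoallylic alcohol under neutral conditions that leave the diene and silyl ether untouched.

Step 12
Reactants: 18 tert-butyl{[(2R,3E,5E)-8-iodo-2,6-dimethylocta-3,5-dien-1-yl]oxy}dimethylsilane; 10 (4aS,8aS)-2,5,5,8a-tetramethyl-3,4,4a,5,6,7,8,8a-octahydronaphthalen-1-yl trifluoromethanesulfonate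
Product: 20 tert-butyl({(2R,3E,5E)-2,6-dimethyl-8-[(4aS,8aS)-2,5,5,8a-tetramethyl-3,4,4a,5,6,7,8,8a-octahydronaphthalen-1-yl]octa-3,5-dien-1-yl}oxy)dimethylsilane, via alkylzinc iodide 19 (not isolated)
Conditions: Zn dust, LiCl, THF, 40 °C; then 10, Pd(OAc)2 (5 mol %), SPhos (10 mol %), THF/NMP, 50 °C
Reagents that add atoms: zinc, [Zn] (in 19 only)
Why: sp3–sp2 Negishi coupling, in which zinc inserts into the primary C–I bond and the alkylzinc transfers to the alkenylpalladium formed from the triflate, the bulky electron-rich phosphine favouring reductive elimination over β-hydride elimination.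

Step 13
Reactants: 20 silyl ether from step 12
Product: 21 (2R,3E,5E)-2,6-dimethyl-8-[(4aS,8aS)-2,5,5,8a-tetramethyl-3,4,4a,5,6,7,8,8a-octahydronaphthalen-1-yl]octa-3,5-dien-1-ol
Conditions: Bu4NF, THF, 0 °C → rt
Reagents that add atoms: none
Why: Fluoride cleaves the Si–O bond; nothing else in the molecule is fluoride- or base-sensitive at this oxidation level.

Step 14
Reactants: 21 dienol from step 13
Product: 23 (2R,3E,5E)-2,6-dimethyl-8-[(4aS,8aS)-2,5,5,8a-tetramethyl-3,4,4a,5,6,7,8,8a-octahydronaphthalen-1-yl]octa-3,5-dienoic acid (target), via dienal 22 (not isolated)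
Conditions: Dess–Martin periodinane, NaHCO3, CH2Cl2, 0 °C; then NaClO2, NaH2PO4, 2-methyl-2-butene (excess), t-BuOH/H2O, 0 °C
Reagents that add atoms: sodium chlorite, [Na+].[O-]Cl=O
Why: Buffered Dess–Martin oxidation followed at once by Pinnick oxidation keeps the epimerisable, deconjugated α-methyl aldehyde short-lived and near neutral, and the alkene scavenger protects the tetrasubstituted alkene and the diene from hypochlorous acid.

Compound list
1 | methyl 3,3-dimethylpent-4-enoate | COC(=O)CC(C)(C)C=C | starting material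
2 | 3,3-dimethylpent-4-en-1-ol | OCCC(C)(C)C=C | intermediate
3 | 5-iodo-3,3-dimethylpent-1-ene | ICCC(C)(C)C=C | intermediate
4 | 2-methylpent-1-en-3-one | CCC(=O)C(C)=C | starting material
5 | 4,8,8-trimethyldec-9-en-3-one (racemic) | CCC(=O)C(C)CCCC(C)(C)C=C | intermediate
6 | 2,2,6-trimethyl-7-oxononanal (racemic) | CCC(=O)C(C)CCCC(C)(C)C=O | intermediate (not isolated)
7 | (E)-4,4,8-trimethyl-9-oxoundec-2-enal (racemic at C8) | CCC(=O)C(C)CCCC(C)(C)/C=C/C=O | intermediate
8 | 2-[(1S,2S)-2,6,6-trimethyl-2-propanoylcyclohexyl]acetaldehyde | CCC(=O)[C@@]1(C)CCCC(C)(C)[C@@H]1CC=O | intermediate (not isolated)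
9 | (4aS,8aS)-2,5,5,8a-tetramethyl-4a,5,6,7,8,8a-hexahydronaphthalen-1(4H)-one | O=C1[C@@]2(C)CCCC(C)(C)[C@@H]2CC=C1C | intermediate
10 | (4aS,8aS)-2,5,5,8a-tetramethyl-3,4,4a,5,6,7,8,8a-octahydronaphthalen-1-yl trifluoromethanesulfonate | CC1=C(OS(=O)(=O)C(F)(F)F)[C@@]2(C)CCCC(C)(C)[C@@H]2CC1 | intermediate
11 | methyl (S)-3-hydroxy-2-methylpropanoate | COC(=O)[C@@H](C)CO | starting material
12 | methyl (S)-3-[(tert-butyldimethylsilyl)oxy]-2-methylpropanoate | COC(=O)[C@@H](C)CO[Si](C)(C)C(C)(C)C | intermediate
13 | (S)-3-[(tert-butyldimethylsilyl)oxy]-2-methylpropanal | O=C[C@@H](C)CO[Si](C)(C)C(C)(C)C | intermediate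
14 | tert-butyl{[(2R,3E)-4-iodo-2-methylbut-3-en-1-yl]oxy}dimethylsilane | I/C=C/[C@@H](C)CO[Si](C)(C)C(C)(C)C | intermediate
15 | but-3-yn-1-ol | C#CCCO | starting material
16 | dimethylaluminium (3E)-4-(dimethylalumanyl)-3-methylbut-3-en-1-olate | C[Al](C)OCC/C(C)=C/[Al](C)C | intermediate (not isolated)
17 | (3E,5E,7R)-8-[(tert-butyldimethylsilyl)oxy]-3,7-dimethylocta-3,5-dien-1-ol | OCC/C(C)=C/C=C/[C@@H](C)CO[Si](C)(C)C(C)(C)C | intermediate
18 | tert-butyl{[(2R,3E,5E)-8-iodo-2,6-dimethylocta-3,5-dien-1-yl]oxy}dimethylsilane | ICC/C(C)=C/C=C/[C@@H](C)CO[Si](C)(C)C(C)(C)C | intermediate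
19 | {(3E,5E,7R)-8-[(tert-butyldimethylsilyl)oxy]-3,7-dimethylocta-3,5-dien-1-yl}zinc iodide | I[Zn]CC/C(C)=C/C=C/[C@@H](C)CO[Si](C)(C)C(C)(C)C | intermediate (not isolated)
20 | tert-butyl({(2R,3E,5E)-2,6-dimethyl-8-[(4aS,8aS)-2,5,5,8a-tetramethyl-3,4,4a,5,6,7,8,8a-octahydronaphthalen-1-yl]octa-3,5-dien-1-yl}oxy)dimethylsilane | CC1=C(CC/C(C)=C/C=C/[C@@H](C)CO[Si](C)(C)C(C)(C)C)[C@@]2(C)CCCC(C)(C)[C@@H]2CC1 | intermediate
21 | (2R,3E,5E)-2,6-dimethyl-8-[(4aS,8aS)-2,5,5,8a-tetramethyl-3,4,4a,5,6,7,8,8a-octahydronaphthalen-1-yl]octa-3,5-dien-1-ol | CC1=C(CC/C(C)=C/C=C/[C@@H](C)CO)[C@@]2(C)CCCC(C)(C)[C@@H]2CC1 | intermediate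
22 | (2R,3E,5E)-2,6-dimethyl-8-[(4aS,8aS)-2,5,5,8a-tetramethyl-3,4,4a,5,6,7,8,8a-octahydronaphthalen-1-yl]octa-3,5-dienal | CC1=C(CC/C(C)=C/C=C/[C@@H](C)C=O)[C@@]2(C)CCCC(C)(C)[C@@H]2CC1 | intermediate (not isolated)
23 | (2R,3E,5E)-2,6-dimethyl-8-[(4aS,8aS)-2,5,5,8a-tetramethyl-3,4,4a,5,6,7,8,8a-octahydronaphthalen-1-yl]octa-3,5-dienoic acid | CC1=C(CC/C(C)=C/C=C/[C@@H](C)C(=O)O)[C@@]2(C)CCCC(C)(C)[C@@H]2CC1 | target

Total step count: 14. Longest linear sequence: 9 steps (steps 1–6, then 12–14); the side-chain branch (steps 7–11) joins at step 12.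

Steps most likely to fail

Step 5. The unactivated ketone enol may add too slowly to the hindered iminium ion, so that intermolecular condensation of the enal competes, and facial control at C10 may be incomplete, giving some cis-fused material. The fallback separates nucleophile generation from the cyclisation and sets out from 7. Soft enolisation (Me3SiCl, NaI, Et3N, MeCN) should give mainly the more substituted silyl enol ether, (2E)-4,4,8-trimethyl-9-[(trimethylsilyl)oxy]undeca-2,8-dienal F1; its regioisomer cannot cyclise and is recycled by hydrolysis. F1 is then cyclised by an intramolecular Mukaiyama–Michael addition under the same (S)-amine/acid iminium catalysis, which should give keto aldehyde 8 after loss of the silyl group. A separate aldol condensation (KOH, MeOH) closes ring B, and the route is rejoined at 9.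

Step 12. Slow oxidative addition and transmetalation at the tetrasubstituted triflate, flanked by the quaternary C10, may let β-hydride elimination and protodemetalation consume the valuable alkylzinc reagent. The fallback puts a small, cheap nucleophile on the hindered carbon first and builds the diene afterwards; it sets out from 10. (4-Bromobut-1-yn-1-yl)trimethylsilane is converted with zinc into [4-(trimethylsilyl)but-3-yn-1-yl]zinc bromide F2, which is used in excess in the Negishi coupling with 10 to give trimethyl{4-[(4aS,8aS)-2,5,5,8a-tetramethyl-3,4,4a,5,6,7,8,8a-octahydronaphthalen-1-yl]but-1-yn-1-yl}silane F3. K2CO3 in MeOH gives the terminal alkyne (4aS,8aS)-1-(but-3-yn-1-yl)-2,5,5,8a-tetramethyl-3,4,4a,5,6,7,8,8a-octahydronaphthalene F4. Zirconium-catalysed methylalumination (Me3Al, Cp2ZrCl2) gives the alkenylalane dimethyl{(1E)-2-methyl-4-[(4aS,8aS)-2,5,5,8a-tetramethyl-3,4,4a,5,6,7,8,8a-octahydronaphthalen-1-yl]but-1-en-1-yl}alumane F5, which is coupled in the same flask with vinyl iodide 14 (ZnCl2, Pd(PPh3)4). The route is rejoined at 20; steps 10 and 11 are then not needed.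

Step 4. The neopentyl aldehyde may react sluggishly with the formyl ylide, and the less hindered product enal may be homologated a second time. The fallback sets out from 6, isolated after the ozonolysis. Horner–Wadsworth–Emmons olefination with triethyl phosphonoacetate (LiCl, DBU, MeCN) gives ethyl (2E)-4,4,8-trimethyl-9-oxoundec-2-enoate F6, which cannot over-react. Reduction of both carbonyl groups with i-Bu2AlH gives (2E)-4,4,8-trimethylundec-2-ene-1,9-diol F7, and double oxidation with Dess–Martin periodinane rejoins the route at 7.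

Further compounds
F1 | step 5 | (2E)-4,4,8-trimethyl-9-[(trimethylsilyl)oxy]undeca-2,8-dienal | CCC(O[Si](C)(C)C)=C(C)CCCC(C)(C)/C=C/C=O
F2 | step 12 | [4-(trimethylsilyl)but-3-yn-1-yl]zinc bromide | Br[Zn]CCC#C[Si](C)(C)C
F3 | step 12 | trimethyl{4-[(4aS,8aS)-2,5,5,8a-tetramethyl-3,4,4a,5,6,7,8,8a-octahydronaphthalen-1-yl]but-1-yn-1-yl}silane | CC1=C(CCC#C[Si](C)(C)C)[C@@]2(C)CCCC(C)(C)[C@@H]2CC1
F4 | step 12 | (4aS,8aS)-1-(but-3-yn-1-yl)-2,5,5,8a-tetramethyl-3,4,4a,5,6,7,8,8a-octahydronaphthalene | CC1=C(CCC#C)[C@@]2(C)CCCC(C)(C)[C@@H]2CC1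
F5 | step 12 | dimethyl{(1E)-2-methyl-4-[(4aS,8aS)-2,5,5,8a-tetramethyl-3,4,4a,5,6,7,8,8a-octahydronaphthalen-1-yl]but-1-en-1-yl}alumane | CC1=C(CC/C(C)=C/[Al](C)C)[C@@]2(C)CCCC(C)(C)[C@@H]2CC1
F6 | step 4 | ethyl (2E)-4,4,8-trimethyl-9-oxoundec-2-enoate | CCOC(=O)/C=C/C(C)(C)CCCC(C)C(=O)CC
F7 | step 4 | (2E)-4,4,8-trimethylundec-2-ene-1,9-diol | OC/C=C/C(C)(C)CCCC(C)C(O)CC
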